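The route rests on opening ring A of the eremophilane core at the C4–C5 and C1–C10 bonds. A single catalytic enantioselective Diels–Alder reaction between 2-methoxy-5-methyl-1,4-benzoquinone and (Z)-3-(tert-butyldimethylsilyloxy)penta-1,3-diene builds ring A against the quinone ring (future ring B), creates the quaternary C5 together with C4 and C10, and places oxygen at C3, C8 and C9, where the target carries its ester and its diol. The feature exploited is this match: oxygenated C3 in ring A, vicinal oxygens at C8/C9 in ring B and the angular C5 methyl beside the C4 methyl. Both precursors are achiral and one step from commodity chemicals.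

Key step: step 3

Remark: eremophilane numbering is used throughout (ring A = C1–C5 and C10, ring B = C5–C10, methyl groups on C4 and C5, isopropenyl on C7); β is the face of the C5 methyl group, α the opposite face; intermediates without the isopropenyl group are named as 11,12,13-trinoreremophilanes (4,5-dimethyldecalins).

Assumption: the BINOL ligand is used as the enantiomer that gives the (4aR) adduct; a trial shows the sense of induction.

Step 1
Reactants: 1 2-methyl-1,4-benzoquinone (2 equiv, the second equivalent acting as oxidant)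
Product: 3 2-methoxy-5-methyl-1,4-benzoquinone, via hydroquinone 2 (not isolated)
Conditions: MeOH, ZnCl2, reflux
Reagents that add atoms: methanol, CO
Why: Lewis-acid-promoted conjugate addition of methanol to the unsubstituted double bond, at the carbon para to the methyl group, gives hydroquinone 2, which the second equivalent of 1 oxidises to the quinone (quinone–hydroquinone redox exchange).

Step 2
Reactants: 4 pent-1-en-3-one
Product: 5 (Z)-3-(tert-butyldimethylsilyloxy)penta-1,3-diene
Conditions: TBSOTf, Et3N, Et2O, 0 °C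
Reagents that add atoms: tert-butyldimethylsilyl trifluoromethanesulfonate, CC(C)(C)[Si](C)(C)OS(=O)(=O)C(F)(F)F
Why: Soft enolisation and O-silylation of the ethyl ketone (silyl enol ether formation) should give mainly the Z enol ether, with the C-methyl trans to the vinyl group to avoid allylic strain, which puts that methyl on the outside of the s-cis diene.

Step 3
Reactants: 3 2-methoxy-5-methyl-1,4-benzoquinone; 5 (Z)-3-(tert-butyldimethylsilyloxy)penta-1,3-diene
Product: 6 cis-fused adduct (4aR,5S,8aS)-6-(tert-butyldimethylsilyloxy)-2-methoxy-4a,5-dimethyl-4a,5,8,8a-tetrahydronaphthalene-1,4-dione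
Conditions: TiCl2(OiPr)2 (0.3 equiv), BINOL (0.3 equiv, the enantiomer that delivers the (4aR) adduct), 4 Å molecular sieves, toluene, −60 → −10 °C
Reagents that add atoms: none
Why: An asynchronous endo [4+2] cycloaddition joins the two diene termini to the methyl-bearing quinone double bond and forms C4–C5 and C1–C10; the closest known reaction type is the BINOL–titanium-catalysed Diels–Alder reaction of quinones with 2-silyloxydienes, combined with the classical cycloaddition of methoxytoluquinone at its methylated double bond. Ring A is closed as a cyclohexene by intermolecular [4+2] annulation onto the quinone, which becomes ring B. C5 is set by the BINOL ligand, which shields one face of the titanium-bound quinone; C10 follows from suprafacial addition (H cis to the C5 methyl); C4 follows from the endo transition state and the Z enol ether, whose outward methyl ends up trans to the C5 methyl. The step needs site selectivity, which is given because the other quinone double bond is part of a vinylogous ester and stays inert, and regioselectivity, which two-point binding of titanium to the C9 carbonyl and the 8-methoxy oxygen should secure by polarising the double bond so that C5 accepts the more nucleophilic, methyl-substituted diene carbon.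

Step 4
Reactants: 6 cis-fused adduct
Product: 8 trans-fused trione 8-methoxy-4β,5β-dimethyl-10αH-11,12,13-trinoreremophil-7-ene-3,6,9-trione, via cis-fused trione 7 (not isolated)
Conditions: NaOMe (0.3 equiv), MeOH–THF, argon, 0 °C → rt
Reagents that add atoms: none
Why: Methoxide cleaves the silyl enol ether to the C3 ketone and then equilibrates C10 and C4 by reversible enolisation (base-mediated epimerisation) towards the trans-fused decalin with an equatorial 4β-methyl group, expected to be the most stable isomer because the axial C5 methyl then meets only one syn-axial hydrogen (C3, C7 and C9 are trigonal); minor epimers are separated and resubmitted.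

Step 5
Reactants: 8 trans-fused trione
Product: 10 3β,9β-dihydroxy-4β,5β-dimethyl-10αH-11,12,13-trinoreremophil-6-en-8-one, via triol enol ether 9 (not isolated)
Conditions: LiAlH4, THF, −78 → 0 °C; then 1 M HCl, THF, rt
Reagents that add atoms: water, O
Why: LiAlH4 reduces all three carbonyl groups by 1,2-addition, mainly from the α face anti to the axial C5 methyl (axial 3β- and 9β-alcohols), and aqueous acid then ionises the C6 carbinol of the methyl enol ether and hydrolyses it to the transposed enone (Stork–Danheiser-type enone transposition); the C6 stereocentre is lost, and any C9 or C3 epimer converges in steps 7 and 13.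

Step 6
Reactants: 10 3β,9β-dihydroxy enone
Product: 11 3β,9β-bis(tert-butyldimethylsilyloxy)-4β,5β-dimethyl-10αH-11,12,13-trinoreremophil-6-en-8-one
Conditions: TBSOTf, 2,6-lutidine, CH2Cl2, −78 → 0 °C
Reagents that add atoms: tert-butyldimethylsilyl trifluoromethanesulfonate, CC(C)(C)[Si](C)(C)OS(=O)(=O)C(F)(F)F
Why: Silyl triflate silylation caps both hindered axial alcohols, so that C9 can next be epimerised through a simple enolate without enediol or diosphenol chemistry of the free ketol.

Step 7
Reactants: 11 3β,9β-bis(silyl ether) enone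
Product: 12 3β,9α-bis(tert-butyldimethylsilyloxy)-4β,5β-dimethyl-10αH-11,12,13-trinoreremophil-6-en-8-one
Conditions: DBU, toluene, 80 °C
Reagents that add atoms: none
Why: Reversible enolisation of the C8 ketone towards C9 (base-mediated epimerisation of an α-silyloxy ketone) should move the silyloxy group from the pseudo-axial β position, where it clashes with the C5 methyl, to the pseudo-equatorial α position; C9–H is the only acidic hydrogen, so no other centre can change.

Step 8
Reactants: 12 3β,9α-bis(silyl ether) enone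
Product: 14 8-trimethylsilyloxy-3β,9α-bis(tert-butyldimethylsilyloxy)-4β,5β-dimethyl-10αH-11,12,13-trinoreremophil-7-ene, via lithium enolate 13 (not isolated)
Conditions: LiBH(s-Bu)3, THF, −78 °C; then Me3SiCl, Et3N, −78 → 0 °C
Reagents that add atoms: chlorotrimethylsilane, C[Si](C)(C)Cl
Why: The bulky borohydride adds hydride to C6 of the enone, whose β-carbon carries no alkyl group besides the ring (1,4-reduction), which gives the C7=C8 enolate regiospecifically, and O-silylation fixes it as the silyl enol ether.

Step 9
Reactants: 14 trimethylsilyl enol ether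
Product: 16 3β,9α-bis(tert-butyldimethylsilyloxy)eremophil-11-en-8-one (7α-isopropenyl), via tin enolate 15 (not isolated)
Conditions: 2-bromopropene, Bu3SnF, Pd2(dba)3 (3 mol %), P(t-Bu)3 (7 mol %), toluene, 80 °C, sealed tube
Reagents that add atoms: 2-bromopropene, C=C(C)Br
Why: Fluoride-driven silicon-to-tin exchange gives the tin enolate, which couples with the alkenyl bromide under palladium catalysis (α-alkenylation of a ketone enolate); the C7–C bond should form on the α face, away from the syn-axial C5 methyl, so the isopropenyl group arrives equatorial, and the neutral medium avoids both epimerisation and migration of the double bond into conjugation.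

Step 10
Reactants: 16 7α-isopropenyl ketone
Product: 17 3β,9α-bis(tert-butyldimethylsilyloxy)eremophil-11-en-8α-ol
Conditions: LiBH(s-Bu)3, THF, −78 °C; H2O quench
Reagents that add atoms: none
Why: The bulky hydride should attack the C8 ketone along the equatorial trajectory from the β face (substrate-controlled ketone reduction), which gives the axial 8α-alcohol cis to both equatorial neighbours.

Step 11
Reactants: 17 bis(silyl ether) alcohol
Product: 18 eremophil-11-ene-3β,8α,9α-triol
Conditions: Bu4NF, THF, 50 °C
Reagents that add atoms: none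
Why: Fluoride cleaves both silyl ethers (desilylation) and touches no stereocentre.

Step 12
Reactants: 18 triol
Product: 19 8α,9α-(isopropylidenedioxy)eremophil-11-en-3β-ol
Conditions: 2,2-dimethoxypropane, pyridinium p-toluenesulfonate (cat.), acetone, rt
Reagents that add atoms: 2,2-dimethoxypropane, COC(C)(C)OC
Why: Only the cis-vicinal 8α,9α-diol can close a five-membered isopropylidene acetal (acetonide formation), which leaves the C3 hydroxyl as the single free alcohol.

Step 13
Reactants: 19 acetonide alcohol
Product: 20 8α,9α-(isopropylidenedioxy)eremophil-11-en-3-one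
Conditions: Dess–Martin periodinane, pyridine, CH2Cl2, 0 °C → rt
Reagents that add atoms: none
Why: Dess–Martin oxidation of the lone secondary alcohol gives the C3 ketone under buffered conditions that leave the equatorial C4 methyl, the acetonide and the alkene alone.

Step 14
Reactants: 20 C3 ketone
Product: 21 8α,9α-(isopropylidenedioxy)eremophil-11-en-3α-ol
Conditions: Li, NH3 (l), THF, MeOH, −78 °C
Reagents that add atoms: none
Why: Dissolving-metal reduction of the ketone is under thermodynamic control and should give the equatorial 3α-alcohol, whereas hydride reagents give the axial alcohol because the C5 methyl blocks the axial approach; the isolated alkene and the acetonide are inert.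

Step 15
Reactants: 22 (S)-pent-1-yn-3-ol
Product: 24 (S)-4-hydroxyhex-2-ynoic acid, via dilithiated pentynol 23 (not isolated)
Conditions: n-BuLi (2.2 equiv), THF, −78 → −40 °C; CO2; then 1 M HCl
Reagents that add atoms: carbon dioxide, O=C=O
Why: Double deprotonation gives the lithium alkoxide–acetylide, whose carbon adds to CO2 (carboxylation of an alkynyllithium); the carbinol stereocentre is not involved.

Step 16
Reactants: 24 (S)-4-hydroxyhex-2-ynoic acid
Product: 25 4-methoxybenzyl (S)-4-hydroxyhex-2-ynoate
Conditions: 4-methoxybenzyl chloride, KHCO3, DMF, rt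
Reagents that add atoms: 4-methoxybenzyl chloride, COc1ccc(CCl)cc1
Why: Under weakly basic conditions the carboxylate is alkylated and the alcohol is not (ester formation by O-alkylation of a carboxylate).

Step 17
Reactants: 25 4-methoxybenzyl (S)-4-hydroxyhex-2-ynoate; 26 hex-2-ynoic acid
Product: 27 4-methoxybenzyl (S)-4-(hex-2-ynoyloxy)hex-2-ynoate
Conditions: DCC, DMAP (cat.), CH2Cl2, 0 °C
Reagents that add atoms: none
Why: Carbodiimide coupling (Steglich esterification) acylates the propargylic alcohol with retention at the stereocentre.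

Step 18
Reactants: 27 4-methoxybenzyl diynoate
Product: 28 (S)-4-(hex-2-ynoyloxy)hex-2-ynoic acid
Conditions: CF3CO2H, anisole, CH2Cl2, 0 °C
Reagents that add atoms: none
Why: Acidolysis cleaves only the 4-methoxybenzyl ester, whose benzylic cation is trapped by anisole, while the inner propargylic ester is stable to acid.

Step 19
Reactants: 21 8α,9α-(isopropylidenedioxy)eremophil-11-en-3α-ol; 28 (S)-4-(hex-2-ynoyloxy)hex-2-ynoic acid
Product: 29 3α-[(4S)-4-(hex-2-ynoyloxy)hex-2-ynoyloxy]-8α,9α-(isopropylidenedioxy)eremophil-11-ene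
Conditions: DCC, DMAP (cat.), CH2Cl2, −20 → 0 °C
Reagents that add atoms: none
Why: Steglich esterification of the equatorial 3α-alcohol, the only free hydroxyl, with an alkynoic acid, which cannot suffer the Z-to-E isomerisation that threatens Z-enoic acids during acylation.

Step 20
Reactants: 29 acetonide diynoate
Product: 30 3α-[(4S)-4-(hex-2-ynoyloxy)hex-2-ynoyloxy]eremophil-11-ene-8α,9α-diol
Conditions: AcOH–H2O (4:1), 40 °C
Reagents that add atoms: none
Why: Mild aqueous acid hydrolyses the acetonide (acetal hydrolysis), and the esters, alkynes and isopropenyl group should survive.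

Step 21
Reactants: 30 diynoate diol
Product: 31 CNP0271544.1, 3α-{(2Z,4S)-4-[(2Z)-hex-2-enoyloxy]hex-2-enoyloxy}eremophil-11-ene-8α,9α-diol
Conditions: H2 (1 atm), Pd/CaCO3 poisoned with Pb(OAc)2, quinoline, EtOAc, rt
Reagents that add atoms: none
Why: Syn addition of hydrogen on the poisoned palladium surface should reduce both ynoates to Z-enoates (semihydrogenation under Lindlar conditions) and leave the 1,1-disubstituted alkene untouched.

Compound list

1 | 2-methyl-1,4-benzoquinone (toluquinone) | CC1=CC(=O)C=CC1=O | starting material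
2 | 2-methoxy-5-methylbenzene-1,4-diol | COc1cc(O)c(C)cc1O | intermediate
3 | 2-methoxy-5-methyl-1,4-benzoquinone | COC1=CC(=O)C(C)=CC1=O | intermediate
4 | pent-1-en-3-one | C=CC(=O)CC | starting material
5 | (Z)-3-(tert-butyldimethylsilyloxy)penta-1,3-diene | C=C/C(O[Si](C)(C)C(C)(C)C)=C/C | intermediate
6 | cis-fused adduct, (4aR,5S,8aS)-6-(tert-butyldimethylsilyloxy)-2-methoxy-4a,5-dimethyl-4a,5,8,8a-tetrahydronaphthalene-1,4-dione (C2=C3 silyl enol ether, 4α-methyl, 5β-methyl, 10β-H, 6,9-dione, 8-methoxy-7-ene) | COC1=CC(=O)[C@]2(C)[C@H](C)C(O[Si](C)(C)C(C)(C)C)=CC[C@@H]2C1=O | intermediate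
7 | cis-fused trione, 8-methoxy-4α,5β-dimethyl-10βH-11,12,13-trinoreremophil-7-ene-3,6,9-trione | COC1=CC(=O)[C@]2(C)[C@H](C)C(=O)CC[C@@H]2C1=O | intermediate
8 | trans-fused trione, 8-methoxy-4β,5β-dimethyl-10αH-11,12,13-trinoreremophil-7-ene-3,6,9-trione | COC1=CC(=O)[C@]2(C)[C@@H](C)C(=O)CC[C@H]2C1=O | intermediate
9 | triol enol ether, 8-methoxy-4β,5β-dimethyl-10αH-11,12,13-trinoreremophil-7-ene-3β,6β,9β-triol | COC1=C[C@@H](O)[C@]2(C)[C@@H](C)[C@@H](O)CC[C@H]2[C@H]1O | intermediate
10 | 3β,9β-dihydroxy-4β,5β-dimethyl-10αH-11,12,13-trinoreremophil-6-en-8-one | O=C1C=C[C@]2(C)[C@@H](C)[C@@H](O)CC[C@H]2[C@H]1O | intermediate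
11 | 3β,9β-bis(tert-butyldimethylsilyloxy)-4β,5β-dimethyl-10αH-11,12,13-trinoreremophil-6-en-8-one | O=C1C=C[C@]2(C)[C@@H](C)[C@@H](O[Si](C)(C)C(C)(C)C)CC[C@H]2[C@H]1O[Si](C)(C)C(C)(C)C | intermediate
12 | 3β,9α-bis(tert-butyldimethylsilyloxy)-4β,5β-dimethyl-10αH-11,12,13-trinoreremophil-6-en-8-one | O=C1C=C[C@]2(C)[C@@H](C)[C@@H](O[Si](C)(C)C(C)(C)C)CC[C@H]2[C@@H]1O[Si](C)(C)C(C)(C)C | intermediate
13 | lithium enolate, lithium 3β,9α-bis(tert-butyldimethylsilyloxy)-4β,5β-dimethyl-10αH-11,12,13-trinoreremophil-7-en-8-olate | [Li]OC1=CC[C@]2(C)[C@@H](C)[C@@H](O[Si](C)(C)C(C)(C)C)CC[C@H]2[C@@H]1O[Si](C)(C)C(C)(C)C | intermediate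
14 | 8-trimethylsilyloxy-3β,9α-bis(tert-butyldimethylsilyloxy)-4β,5β-dimethyl-10αH-11,12,13-trinoreremophil-7-ene | C[Si](C)(C)OC1=CC[C@]2(C)[C@@H](C)[C@@H](O[Si](C)(C)C(C)(C)C)CC[C@H]2[C@@H]1O[Si](C)(C)C(C)(C)C | intermediate
15 | tin enolate, 8-tributylstannyloxy analogue of 14 | CCCC[Sn](CCCC)(CCCC)OC1=CC[C@]2(C)[C@@H](C)[C@@H](O[Si](C)(C)C(C)(C)C)CC[C@H]2[C@@H]1O[Si](C)(C)C(C)(C)C | intermediate
16 | 3β,9α-bis(tert-butyldimethylsilyloxy)eremophil-11-en-8-one (7α-isopropenyl, 4β,5β-dimethyl, 10α-H) | C=C(C)[C@@H]1C[C@]2(C)[C@@H](C)[C@@H](O[Si](C)(C)C(C)(C)C)CC[C@H]2[C@H](O[Si](C)(C)C(C)(C)C)C1=O | intermediate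
17 | 3β,9α-bis(tert-butyldimethylsilyloxy)eremophil-11-en-8α-ol | C=C(C)[C@@H]1C[C@]2(C)[C@@H](C)[C@@H](O[Si](C)(C)C(C)(C)C)CC[C@H]2[C@H](O[Si](C)(C)C(C)(C)C)[C@@H]1O | intermediate
18 | eremophil-11-ene-3β,8α,9α-triol | C=C(C)[C@@H]1C[C@]2(C)[C@@H](C)[C@@H](O)CC[C@H]2[C@H](O)[C@@H]1O | intermediate
19 | 8α,9α-(isopropylidenedioxy)eremophil-11-en-3β-ol | C=C(C)[C@@H]1C[C@]2(C)[C@@H](C)[C@@H](O)CC[C@H]2[C@@H]3OC(C)(C)O[C@H]13 | intermediate
20 | 8α,9α-(isopropylidenedioxy)eremophil-11-en-3-one | C=C(C)[C@@H]1C[C@]2(C)[C@@H](C)C(=O)CC[C@H]2[C@@H]3OC(C)(C)O[C@H]13 | intermediate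
21 | 8α,9α-(isopropylidenedioxy)eremophil-11-en-3α-ol | C=C(C)[C@@H]1C[C@]2(C)[C@@H](C)[C@H](O)CC[C@H]2[C@@H]3OC(C)(C)O[C@H]13 | intermediate
22 | (S)-pent-1-yn-3-ol | CC[C@H](O)C#C | starting material
23 | dilithiated pentynol, lithium alkoxide and lithium acetylide of 22 | CC[C@H](O[Li])C#C[Li] | intermediate
24 | (S)-4-hydroxyhex-2-ynoic acid | CC[C@H](O)C#CC(=O)O | intermediate
25 | 4-methoxybenzyl (S)-4-hydroxyhex-2-ynoate | CC[C@H](O)C#CC(=O)OCc1ccc(OC)cc1 | intermediate
26 | hex-2-ynoic acid | CCCC#CC(=O)O | starting material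
27 | 4-methoxybenzyl (S)-4-(hex-2-ynoyloxy)hex-2-ynoate | CC[C@H](OC(=O)C#CCCC)C#CC(=O)OCc1ccc(OC)cc1 | intermediate
28 | (S)-4-(hex-2-ynoyloxy)hex-2-ynoic acid | CC[C@H](OC(=O)C#CCCC)C#CC(=O)O | intermediate
29 | 3α-[(4S)-4-(hex-2-ynoyloxy)hex-2-ynoyloxy]-8α,9α-(isopropylidenedioxy)eremophil-11-ene | C=C(C)[C@@H]1C[C@]2(C)[C@@H](C)[C@H](OC(=O)C#C[C@H](CC)OC(=O)C#CCCC)CC[C@H]2[C@@H]3OC(C)(C)O[C@H]13 | intermediate
30 | 3α-[(4S)-4-(hex-2-ynoyloxy)hex-2-ynoyloxy]eremophil-11-ene-8α,9α-diol | C=C(C)[C@@H]1C[C@]2(C)[C@@H](C)[C@H](OC(=O)C#C[C@H](CC)OC(=O)C#CCCC)CC[C@H]2[C@H](O)[C@@H]1O | intermediate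
31 | CNP0271544.1, 3α-{(2Z,4S)-4-[(2Z)-hex-2-enoyloxy]hex-2-enoyloxy}eremophil-11-ene-8α,9α-diol (4β,5β-dimethyl, 7α-isopropenyl, 10α-H) | C=C(C)[C@@H]1C[C@]2(C)[C@@H](C)[C@H](OC(=O)/C=C\[C@H](CC)OC(=O)/C=C\CCC)CC[C@H]2[C@H](O)[C@@H]1O | target

Total step count: 21. Longest linear sequence: 16 steps (steps 1, 3–14 and 19–21).

Steps most likely to fail

Step 3. The cycloaddition may show insufficient facial or regiochemical control at the hindered, methyl-bearing double bond, or stop as an open Mukaiyama–Michael adduct. The fallback replaces asymmetric catalysis by resolution. It sets out from 3 and 5, which are heated without catalyst in toluene at 80 °C; the classical thermal cycloaddition of methoxytoluquinone should give the same regioisomer, because the C9 carbonyl is the more electron-poor one. This gives 6 as a racemate, that is together with its enantiomer (4aS,5R,8aR)-6-(tert-butyldimethylsilyloxy)-2-methoxy-4a,5-dimethyl-4a,5,8,8a-tetrahydronaphthalene-1,4-dione F1. The two are separated by preparative chromatography on a chiral stationary phase, and the route is rejoined at 6.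

Step 9. Transmetallation or carbon–carbon reductive elimination at the hindered enolate may be slow, so that β-hydride elimination returns enone 12 or protodemetallation gives the unsubstituted ketone. The fallback builds the C7–C bond on the enone instead and sets out from 12. Iodination with I2 and pyridine in CH2Cl2 should give 7-iodo-3β,9α-bis(tert-butyldimethylsilyloxy)-4β,5β-dimethyl-10αH-11,12,13-trinoreremophil-6-en-8-one F2. Suzuki coupling with isopropenylboronic acid pinacol ester (Pd(PPh3)4, K3PO4, dioxane–H2O) should give 3β,9α-bis(tert-butyldimethylsilyloxy)eremophila-6,11-dien-8-one F3. Conjugate reduction with LiBH(s-Bu)3 at −78 °C and protonation of the dienolate at C7 returns to 16. In this variant the C7 configuration rests on that protonation and on the strong equatorial preference of the isopropenyl group, so it is less secure than in the main route.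

Step 21. The double semihydrogenation on the fully elaborated substrate may over-reduce the conjugated Z-alkenes or stall after one alkyne, leaving mixtures that are hard to separate. The fallback fixes the alkene geometry on the small fragment and sets out from 27. Semihydrogenation over Pd/CaCO3 poisoned with Pb(OAc)2 and quinoline should give 4-methoxybenzyl (2Z,4S)-4-[(2Z)-hex-2-enoyloxy]hex-2-enoate F4, which is purified at this stage. Acidolysis (CF3CO2H, anisole) gives (2Z,4S)-4-[(2Z)-hex-2-enoyloxy]hex-2-enoic acid F5. Yamaguchi esterification with 21 (2,4,6-trichlorobenzoyl chloride, Et3N, then DMAP, toluene, 0 °C, kept cold to limit Z-to-E isomerisation) gives 3α-{(2Z,4S)-4-[(2Z)-hex-2-enoyloxy]hex-2-enoyloxy}-8α,9α-(isopropylidenedioxy)eremophil-11-ene F6. Aqueous acetic acid then removes the acetonide and the route arrives at 31.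

Further compounds

F1 | step 3 | (4aS,5R,8aR)-6-(tert-butyldimethylsilyloxy)-2-methoxy-4a,5-dimethyl-4a,5,8,8a-tetrahydronaphthalene-1,4-dione (enantiomer of 6) | COC1=CC(=O)[C@@]2(C)[C@@H](C)C(O[Si](C)(C)C(C)(C)C)=CC[C@H]2C1=O
F2 | step 9 | 7-iodo-3β,9α-bis(tert-butyldimethylsilyloxy)-4β,5β-dimethyl-10αH-11,12,13-trinoreremophil-6-en-8-one | O=C1C(I)=C[C@]2(C)[C@@H](C)[C@@H](O[Si](C)(C)C(C)(C)C)CC[C@H]2[C@@H]1O[Si](C)(C)C(C)(C)C
F3 | step 9 | 3β,9α-bis(tert-butyldimethylsilyloxy)eremophila-6,11-dien-8-one | C=C(C)C1=C[C@]2(C)[C@@H](C)[C@@H](O[Si](C)(C)C(C)(C)C)CC[C@H]2[C@H](O[Si](C)(C)C(C)(C)C)C1=O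
F4 | step 21 | 4-methoxybenzyl (2Z,4S)-4-[(2Z)-hex-2-enoyloxy]hex-2-enoate | CC[C@H](OC(=O)/C=C\CCC)/C=C\C(=O)OCc1ccc(OC)cc1
F5 | step 21 | (2Z,4S)-4-[(2Z)-hex-2-enoyloxy]hex-2-enoic acid | CC[C@H](OC(=O)/C=C\CCC)/C=C\C(=O)O
F6 | step 21 | 3α-{(2Z,4S)-4-[(2Z)-hex-2-enoyloxy]hex-2-enoyloxy}-8α,9α-(isopropylidenedioxy)eremophil-11-ene | C=C(C)[C@@H]1C[C@]2(C)[C@@H](C)[C@H](OC(=O)/C=C\[C@H](CC)OC(=O)/C=C\CCC)CC[C@H]2[C@@H]3OC(C)(C)O[C@H]13
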